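**Amounts first.** You have closed-flask runs and set-ups to rank by the amount of target they deliver.

| flask | starting material | partner | remark | time |
|---|---|---|---|---|
| Saturday's | 0.050 M | 0.050 M | run made earlier |  |
| Friday's | 0.034 M | 0.050 M | run made earlier |  |
| Tuesday's | 0.075 M | 0.050 M | run made earlier |  |
| Monday's | 0.050 M | 0.075 M | run made earlier |  |
| teal | 0.050 M | 0.0500 M | a single well-mixed tank run continuously and read at steady state, 15 min in it on average |  |
| grey | 0.050 M | 0.0500 M | a single well-mixed tank run continuously and read at steady state, 45.0 min in it on average |  |
| amber | 0.050 M | 0.0500 M | a closed flask charged with all of it at once and left for 15 min | 15 min |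
| ochre | 0.050 M (fed, over 15.0 min) | 0.0500 M | all but starting material at the start; starting material goes in evenly over 15.0 min, the run ends at 15 min | 15 min |

| run | time / min | target / % | starting material / % |
|---|---|---|---|
| Saturday's | 4.00 | 3 | 73 |
| Saturday's | 8.00 | 9 | 59 |
| Saturday's | 12.0 | 17 | 51 |
| Saturday's | 15.0 | 20 | 47 |
| Friday's | 1.00 | 0 | 92 |
| Friday's | 3.00 | 4 | 77 |
| Friday's | 6.00 | 5 | 65 |
| Friday's | 10.0 | 11 | 50 |
| Tuesday's | 1.00 | 0 | 92 |
| Tuesday's | 3.00 | 0 | 78 |
| Tuesday's | 6.00 | 7 | 69 |
| Tuesday's | 10.0 | 10 | 60 |
| Monday's | 1.00 | 0 | 88 |
| Monday's | 3.00 | 6 | 69 |
| Monday's | 6.00 | 7 | 51 |
| Monday's | 10.0 | 16 | 39 |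

(scatter of a reading: 1.5 percentage points)

- the stated concentrations are those of everything mixed, before any reaction; amounts are the same in each set-up
- what was read earlier has a scatter of 1.5 percentage points, one standard deviation
- the feed brings no volume worth counting
- the earlier runs were made in a closed, stirred flask
- a reading or a percentage of target counts all its forms, free or not

- the set-up with the highest amount of target at the outlet or at the end, in percent of the starting material put in ("none" if the first two lie within 2 percentage points) (teal / grey / amber / ochre / none)
- amount of target at the outlet or at the end, in percent of the starting material put in, teal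
- amount of target at the outlet or at the end, in percent of the starting material put in, grey
- amount of target at the outlet or at the end, in percent of the starting material put in, amber
- amount of target at the outlet or at the end, in percent of the starting material put in, ochre

**The gap.** In Saturday's run at 12.0 min, starting material reads 51 % and target 17 %, so 32.0 % of the charge is unaccounted for. Read that gap as an intermediate on its way to target. From 8.00 min to 15.0 min, target climbs from 9 % to 20 % while the gap barely moves. Dividing the gap by target's rise per minute gives the intermediate a lifetime of about 20.4 min, as a reading.

**Lag number.** Divide the average stay in a tank by that lifetime. This is the lag number, a Damköhler number, and for grey it is 2.21. It says how many lifetimes the intermediate spends in the tank on average. At steady state, intermediate turns into target as fast as target leaves with the flow, so target divided by intermediate at the outlet should come to about this number. Of what has reacted in grey, 68.8 % should therefore be target.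

**Enough alone?** No, because the number doesn't say how much has reacted. Saturday's run supplies that: charged over left, minus one, is 1.13 at 15.0 min. Scaled to grey's stay, this becomes 3.38, and the tank balance for equal charges leaves 41.6 % of the starting material. My reckoning for grey is 40.2 %. Teal's average stay of 15 min gives a number of 0.737 and a reckoning of 17.1 %. Amber repeats Saturday's run, at 20 %. Ochre's starting material gets on average half of amber's time, so I expect it below amber. Grey ranks first, well ahead.

The forecast gives teal 18 %, grey 41 %, amber 20 % and ochre 9 %, and says “The long residence time wins, so grey is best.”

**The result.** The flask gives teal 18.4 %, grey 40.1 %, amber 21.7 % and ochre 8.99 %, with grey best.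

    intermediate → target (k = 9.20 × 10⁻⁴ s⁻¹)
    starting material + partner → intermediate (k = 0.0310 M⁻¹ s⁻¹)
    2 partner → self-condensation product (k = 0.00390 M⁻¹ s⁻¹)
    partner + target ⇌ idle adduct, settled at all times (K = 5.70 M⁻¹)

**Number checked.** Grey's outlet holds 16.1 % intermediate, so target, idle adduct counted in, stands to intermediate as 2.49, against a lag number of 2.21. In teal, the outlet holds 22.2 % intermediate, and the same ratio is 0.829, against 0.737.

The earlier runs and the new flask were generated by integration on assumed constants; noise was put on by code.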